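**Retrosynthetic overview**
1. Target 21 ⇐ desilylation ⇐ exocyclic enol ether 20 ⇐ carbonyl methylenation of the silylated bromo-δ-lactone 19.
2. The oxane ring is formed last, by 6-endo bromolactonization of the prenylated α-hydroxy acid 17; this sets C-5 from C-3.
3. 17 ⇐ saponification and cross-metathesis of allyl carbinol 14 ⇐ catalyst-controlled addition of allyl-B(pin) 13 to α-keto ester 12; this fragment-joining C–C bond creates C-3.
4. 12 ⇐ the isopropenyl group of bromochloride 6, by allylic oxidation, esterification and ozonolysis.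
5. 6 ⇐ cis-(S)-limonene oxide 2 (cyclohexane ring from the chiral pool) by HBr opening, bromine-assisted chloride substitution and diaxial→diequatorial Br/Cl interchange.

The enantiomer of the valine-derived aminophenol catalyst of step 8 is chosen to deliver allyl to the Re face of the ketone of 12 (giving 2S), and the two C-2 epimers are separable diastereomers.

**Step 1**
Reactants: 1 (S)-limonene
Product: 2 cis-(S)-limonene 1,2-oxide [(1S,2R,4S)-1,2-epoxy-p-menth-8-ene; O trans and CH3 cis to the isopropenyl group]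
Conditions: mCPBA (1.0 equiv), NaHCO3, CH2Cl2, 0 °C; aq. Na2SO3 work-up, concentrate; then pyrrolidine (0.6 equiv), H2O, 100 °C; aq. citric acid wash; distillation
Reagents that add atoms: 3-chloroperoxybenzoic acid (mCPBA), O=C(OO)c1cccc(Cl)c1
Why: Prilezhaev epoxidation picks the electron-richer trisubstituted ring alkene but is not face-selective, so the crude oxide is resolved kinetically by aminolysis, in which only the unwanted trans-oxide can be opened by pyrrolidine at its secondary carbon through a trans-diaxial (Fürst–Plattner) transition state and is washed out as the basic amino alcohol, while 2 would need attack at its tertiary carbon and is recovered as a single diastereomer (about 40% from 1) with the chiral-pool C-4 centre untouched.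

**Step 2**
Reactants: 2 cis-(S)-limonene 1,2-oxide
Product: 3 (1R,2R,5S)-2-bromo-2-methyl-5-(prop-1-en-2-yl)cyclohexan-1-ol
Conditions: 48% aq. HBr (1.05 equiv), Et2O, −20 °C, 15 min
Reagents that add atoms: hydrogen bromide, Br
Why: Acid-promoted epoxide ring opening in which the Markovnikov and the trans-diaxial (Fürst–Plattner) preferences coincide, so bromide enters at the tertiary carbon anti to oxygen and gives the axial tertiary bromide cis to the isopropenyl group next to the axial secondary alcohol, the cold and brief exposure sparing the isopropenyl group.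

**Step 3**
Reactants: 3 (1R,2R,5S)-2-bromo-2-methyl-5-(prop-1-en-2-yl)cyclohexan-1-ol
Product: 6 (1S,2S,4S)-2-bromo-1-chloro-1-methyl-4-(prop-1-en-2-yl)cyclohexane, via bromo mesylate 4 (not isolated), via diaxial bromochloride 5 (not isolated)
Conditions: MsCl, Et3N, CH2Cl2, −20 °C; then Et4NCl (3 equiv), MeCN, 23 → 80 °C
Reagents that add atoms: tetraethylammonium chloride, CC[N+](CC)(CC)CC.[Cl-]
Why: Nucleophilic substitution with neighbouring-group participation followed by the diaxial-to-diequatorial vicinal dihalide rearrangement: the antiperiplanar axial bromine displaces mesylate to form a bromonium ion on the face cis to the isopropenyl group, chloride opens it from the opposite face to give 5, and on warming the two halogens exchange places suprafacially to the stronger tertiary C–Cl and secondary C–Br bonds of 6, which leaves Cl trans and Br cis to the isopropenyl group (both equatorial).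

**Step 4**
Reactants: 6 (1S,2S,4S)-2-bromo-1-chloro-1-methyl-4-(prop-1-en-2-yl)cyclohexane
Product: 8 2-[(1S,3S,4S)-3-bromo-4-chloro-4-methylcyclohexyl]prop-2-enal, via allylic alcohol 7 (not isolated)
Conditions: SeO2 (0.3 equiv), t-BuOOH (2.5 equiv), salicylic acid (cat.), CH2Cl2, 23 °C; then MnO2 (10 equiv), CH2Cl2, 23 °C
Reagents that add atoms: tert-butyl hydroperoxide, CC(C)(C)OO (oxygen relayed by catalytic SeO2, O=[Se]=O)
Why: Riley allylic oxidation (ene reaction then [2,3]-sigmatropic shift, SeO2 turned over by t-BuOOH) attacks the methyl group of the isopropenyl unit in preference to the hindered ring CH, and MnO2 then oxidises only the allylic alcohol to the enal, with no stereocentre involved.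

**Step 5**
Reactants: 8 2-[(1S,3S,4S)-3-bromo-4-chloro-4-methylcyclohexyl]prop-2-enal
Product: 9 2-[(1S,3S,4S)-3-bromo-4-chloro-4-methylcyclohexyl]prop-2-enoic acid
Conditions: NaClO2, NaH2PO4, 35% H2O2, MeCN/H2O, 0 → 23 °C
Reagents that add atoms: sodium chlorite, [Na+].[O-]Cl=O
Why: Pinnick (Lindgren) oxidation converts the enal into the acid under mildly acidic conditions that leave the alkene, the alkyl halides and the ring stereocentres alone, H2O2 scavenging the hypochlorite.

**Step 6**
Reactants: 9 2-[(1S,3S,4S)-3-bromo-4-chloro-4-methylcyclohexyl]prop-2-enoic acid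
Product: 10 methyl 2-[(1S,3S,4S)-3-bromo-4-chloro-4-methylcyclohexyl]prop-2-enoate
Conditions: Me3SiCHN2, toluene/MeOH, 0 °C
Reagents that add atoms: (trimethylsilyl)diazomethane, C[Si](C)(C)C=[N+]=[N-]
Why: Esterification with a diazoalkane is neutral and essentially quantitative and touches no stereocentre.

**Step 7**
Reactants: 10 methyl 2-[(1S,3S,4S)-3-bromo-4-chloro-4-methylcyclohexyl]prop-2-enoate
Product: 12 methyl 2-[(1S,3S,4S)-3-bromo-4-chloro-4-methylcyclohexyl]-2-oxoacetate, via secondary ozonide 11 (not isolated)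
Conditions: O3, CH2Cl2, −78 °C; then Me2S, −78 → 0 °C; used crude
Reagents that add atoms: ozone, [O-][O+]=O
Why: Ozonolysis (Criegee mechanism) of the only remaining alkene followed by reductive work-up gives the α-keto ester, which is kept cold and used crude because the ring CH next to the ketone is epimerisable, although the desired all-equatorial configuration is also the thermodynamically preferred one.

**Step 8**
Reactants: 12 methyl 2-[(1S,3S,4S)-3-bromo-4-chloro-4-methylcyclohexyl]-2-oxoacetate; 13 allylboronic acid pinacol ester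
Product: 14 methyl (2S)-2-[(1S,3S,4S)-3-bromo-4-chloro-4-methylcyclohexyl]-2-hydroxypent-4-enoate
Conditions: 13 (1.5 equiv), aminophenol catalyst 2-{[(3,5-di-tert-butyl-2-hydroxyphenyl)methyl]amino}-N,N,3-trimethylbutanamide (2.5 mol%, the one enantiomer that gives 14), NaOt-Bu (5 mol%), MeOH (1.5 equiv), toluene, 4 °C
Reagents that add atoms: 13 allylboronic acid pinacol ester, C=CCB1OC(C)(C)C(C)(C)O1
Why: Catalytic asymmetric carbonyl allylation (allylboration through a six-membered chair transition state on the catalyst-bound allylboron species) is chemoselective for the activated ketone over the ester and alkyl halides, and the chiral aminophenol, not the distant ring centres, directs the allyl group to the Re face to set the (2S) tertiary carbinol, the minor epimer being a separable diastereomer.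

**Step 9**
Reactants: 14 methyl (2S)-2-[(1S,3S,4S)-3-bromo-4-chloro-4-methylcyclohexyl]-2-hydroxypent-4-enoate; 15 2-methylbut-2-ene
Product: 16 methyl (2S)-2-[(1S,3S,4S)-3-bromo-4-chloro-4-methylcyclohexyl]-2-hydroxy-5-methylhex-4-enoate
Conditions: second-generation Grubbs catalyst RuCl2(=CHPh)(PCy3)(H2IMes) (5 mol%), 15 as co-solvent, CH2Cl2, 40 °C, sealed tube
Reagents that add atoms: 15 2-methylbut-2-ene, CC=C(C)C
Why: Olefin cross-metathesis of a terminal alkene in excess 2-methylbut-2-ene gives the trisubstituted prenyl alkene cleanly and tolerates the free tertiary alcohol, ester and alkyl halides.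

**Step 10**
Reactants: 16 methyl (2S)-2-[(1S,3S,4S)-3-bromo-4-chloro-4-methylcyclohexyl]-2-hydroxy-5-methylhex-4-enoate
Product: 17 (2S)-2-[(1S,3S,4S)-3-bromo-4-chloro-4-methylcyclohexyl]-2-hydroxy-5-methylhex-4-enoic acid
Conditions: LiOH·H2O (3 equiv), THF/MeOH/H2O, 0 → 23 °C; then 1 M HCl
Reagents that add atoms: lithium hydroxide, [Li+].[OH-]
Why: Saponification of the α-hydroxy ester proceeds at low temperature, while the equatorial tertiary chloride and secondary bromide lack an antiperiplanar ring hydrogen for E2 elimination.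

**Step 11**
Reactants: 17 (2S)-2-[(1S,3S,4S)-3-bromo-4-chloro-4-methylcyclohexyl]-2-hydroxy-5-methylhex-4-enoic acid
Product: 18 (3S,5R)-5-bromo-3-[(1S,3S,4S)-3-bromo-4-chloro-4-methylcyclohexyl]-3-hydroxy-6,6-dimethyloxan-2-one
Conditions: NBS (1.1 equiv), NaHCO3, MeCN, −20 → 0 °C
Reagents that add atoms: N-bromosuccinimide, O=C1CCC(=O)N1Br
Why: 6-Endo bromolactonization, in which the carboxylate (a better nucleophile than the hindered tertiary hydroxyl) attacks the tertiary end of the bromonium ion in the Markovnikov sense, proceeds by anti addition through a chair-like transition state with bromine and the bulky cyclohexyl group both equatorial, which sets C-5 as R (Br cis to the cyclohexyl group, trans to OH).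

**Step 12**
Reactants: 18 (3S,5R)-5-bromo-3-[(1S,3S,4S)-3-bromo-4-chloro-4-methylcyclohexyl]-3-hydroxy-6,6-dimethyloxan-2-one
Product: 19 (3S,5R)-5-bromo-3-[(1S,3S,4S)-3-bromo-4-chloro-4-methylcyclohexyl]-6,6-dimethyl-3-[(trimethylsilyl)oxy]oxan-2-one
Conditions: Me3SiOTf (1.5 equiv), 2,6-lutidine (2.5 equiv), CH2Cl2, −78 → 0 °C
Reagents that add atoms: trimethylsilyl trifluoromethanesulfonate, C[Si](C)(C)OS(=O)(=O)C(F)(F)F
Why: Silylation with the silyl triflate and a hindered base caps the hindered tertiary alcohol so that it cannot quench the titanium reagent, without touching any stereocentre.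

**Step 13**
Reactants: 19 (3S,5R)-5-bromo-3-[(1S,3S,4S)-3-bromo-4-chloro-4-methylcyclohexyl]-6,6-dimethyl-3-[(trimethylsilyl)oxy]oxan-2-one
Product: 20 {[(3S,5R)-5-bromo-3-[(1S,3S,4S)-3-bromo-4-chloro-4-methylcyclohexyl]-6,6-dimethyl-2-methylideneoxan-3-yl]oxy}trimethylsilane
Conditions: Tebbe reagent Cp2Ti(μ-CH2)(μ-Cl)AlMe2 (2.5 equiv), pyridine (1 equiv), THF/toluene, −40 → 23 °C; 15% aq. NaOH quench at −10 °C; basic alumina
Reagents that add atoms: Tebbe reagent, C[Al-]1(C)C[Ti](C2C=CC=C2)(C3C=CC=C3)[Cl+]1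
Why: Tebbe methylenation (titanium methylidene [2+2] cycloaddition and cycloreversion) converts the lactone carbonyl into the exocyclic enol ether, which cannot isomerise into the ring because C-3 is quaternary.

**Step 14**
Reactants: 20 {[(3S,5R)-5-bromo-3-[(1S,3S,4S)-3-bromo-4-chloro-4-methylcyclohexyl]-6,6-dimethyl-2-methylideneoxan-3-yl]oxy}trimethylsilane
Product: 21 (3S,5R)-5-bromo-3-[(1S,3S,4S)-3-bromo-4-chloro-4-methylcyclohexyl]-6,6-dimethyl-2-methylideneoxan-3-ol
Conditions: Bu4NF (1.1 equiv), THF, 0 °C; pH 7 phosphate buffer; Et3N-deactivated silica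
Reagents that add atoms: none
Why: Fluoride-mediated desilylation under basic, non-acidic conditions frees the tertiary alcohol without hydrolysing the acid-labile enol ether or eliminating the equatorial halides.

**Compound list**
1 | (S)-limonene, (4S)-1-methyl-4-(prop-1-en-2-yl)cyclohex-1-ene | C=C(C)[C@H]1CCC(C)=CC1 | starting material
2 | cis-(S)-limonene 1,2-oxide, (1S,2R,4S)-1,2-epoxy-p-menth-8-ene (O trans, CH3 cis to isopropenyl) | C=C(C)[C@H]1CC[C@]2(C)O[C@@H]2C1 | intermediate
3 | (1R,2R,5S)-2-bromo-2-methyl-5-(prop-1-en-2-yl)cyclohexan-1-ol | C=C(C)[C@H]1CC[C@@](C)(Br)[C@H](O)C1 | intermediate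
4 | (1R,2R,5S)-2-bromo-2-methyl-5-(prop-1-en-2-yl)cyclohexyl methanesulfonate (not isolated) | C=C(C)[C@H]1CC[C@@](C)(Br)[C@H](OS(C)(=O)=O)C1 | intermediate
5 | (1R,2R,4S)-1-bromo-2-chloro-1-methyl-4-(prop-1-en-2-yl)cyclohexane (halogens diaxial; not isolated) | C=C(C)[C@H]1CC[C@@](C)(Br)[C@H](Cl)C1 | intermediate
6 | (1S,2S,4S)-2-bromo-1-chloro-1-methyl-4-(prop-1-en-2-yl)cyclohexane (halogens diequatorial) | C=C(C)[C@H]1CC[C@](C)(Cl)[C@@H](Br)C1 | intermediate
7 | 2-[(1S,3S,4S)-3-bromo-4-chloro-4-methylcyclohexyl]prop-2-en-1-ol (not isolated) | C=C(CO)[C@H]1CC[C@](C)(Cl)[C@@H](Br)C1 | intermediate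
8 | 2-[(1S,3S,4S)-3-bromo-4-chloro-4-methylcyclohexyl]prop-2-enal | C=C(C=O)[C@H]1CC[C@](C)(Cl)[C@@H](Br)C1 | intermediate
9 | 2-[(1S,3S,4S)-3-bromo-4-chloro-4-methylcyclohexyl]prop-2-enoic acid | C=C(C(=O)O)[C@H]1CC[C@](C)(Cl)[C@@H](Br)C1 | intermediate
10 | methyl 2-[(1S,3S,4S)-3-bromo-4-chloro-4-methylcyclohexyl]prop-2-enoate | C=C(C(=O)OC)[C@H]1CC[C@](C)(Cl)[C@@H](Br)C1 | intermediate
11 | methyl 3-[(1S,3S,4S)-3-bromo-4-chloro-4-methylcyclohexyl]-1,2,4-trioxolane-3-carboxylate (both epimers at the trioxolane carbon; not isolated) | COC(=O)C1(OOCO1)[C@H]2CC[C@](C)(Cl)[C@@H](Br)C2 | intermediate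
12 | methyl 2-[(1S,3S,4S)-3-bromo-4-chloro-4-methylcyclohexyl]-2-oxoacetate | COC(=O)C(=O)[C@H]1CC[C@](C)(Cl)[C@@H](Br)C1 | intermediate
13 | allylboronic acid pinacol ester, 2-allyl-4,4,5,5-tetramethyl-1,3,2-dioxaborolane | C=CCB1OC(C)(C)C(C)(C)O1 | starting material
14 | methyl (2S)-2-[(1S,3S,4S)-3-bromo-4-chloro-4-methylcyclohexyl]-2-hydroxypent-4-enoate | COC(=O)[C@](O)(CC=C)[C@H]1CC[C@](C)(Cl)[C@@H](Br)C1 | intermediate
15 | 2-methylbut-2-ene | CC=C(C)C | starting material
16 | methyl (2S)-2-[(1S,3S,4S)-3-bromo-4-chloro-4-methylcyclohexyl]-2-hydroxy-5-methylhex-4-enoate | COC(=O)[C@](O)(CC=C(C)C)[C@H]1CC[C@](C)(Cl)[C@@H](Br)C1 | intermediate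
17 | (2S)-2-[(1S,3S,4S)-3-bromo-4-chloro-4-methylcyclohexyl]-2-hydroxy-5-methylhex-4-enoic acid | OC(=O)[C@](O)(CC=C(C)C)[C@H]1CC[C@](C)(Cl)[C@@H](Br)C1 | intermediate
18 | (3S,5R)-5-bromo-3-[(1S,3S,4S)-3-bromo-4-chloro-4-methylcyclohexyl]-3-hydroxy-6,6-dimethyloxan-2-one | O=C1OC(C)(C)[C@H](Br)C[C@]1(O)[C@H]1CC[C@](C)(Cl)[C@@H](Br)C1 | intermediate
19 | (3S,5R)-5-bromo-3-[(1S,3S,4S)-3-bromo-4-chloro-4-methylcyclohexyl]-6,6-dimethyl-3-[(trimethylsilyl)oxy]oxan-2-one | O=C1OC(C)(C)[C@H](Br)C[C@]1(O[Si](C)(C)C)[C@H]1CC[C@](C)(Cl)[C@@H](Br)C1 | intermediate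
20 | {[(3S,5R)-5-bromo-3-[(1S,3S,4S)-3-bromo-4-chloro-4-methylcyclohexyl]-6,6-dimethyl-2-methylideneoxan-3-yl]oxy}trimethylsilane | C=C1OC(C)(C)[C@H](Br)C[C@]1(O[Si](C)(C)C)[C@H]1CC[C@](C)(Cl)[C@@H](Br)C1 | intermediate
21 | (3S,5R)-5-bromo-3-[(1S,3S,4S)-3-bromo-4-chloro-4-methylcyclohexyl]-6,6-dimethyl-2-methylideneoxan-3-ol | C=C1OC(C)(C)[C@H](Br)C[C@]1(O)[C@H]1CC[C@](C)(Cl)[C@@H](Br)C1 | target

**Totals**
Total step count: 14. Longest linear sequence: 14 steps (1 → 21); 13 and 15 are bought.

**The three steps most likely to fail**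

Step 3. The mesylate may eliminate instead of ionising through the bromonium ion, and the Br/Cl interchange is an equilibrium whose position is expected, not proven, to favour 6; unconverted 5 is separated and reheated. The fallback brings the halogens in through the chlorohydrin instead of the bromohydrin. It sets out from 1: NBS in aqueous acetone gives the trans-diaxial bromohydrin (1R,2R,4S)-2-bromo-1-methyl-4-(prop-1-en-2-yl)cyclohexan-1-ol F1, and NaOH closes it stereospecifically to trans-(S)-limonene 1,2-oxide F2, the diastereomer of 2. LiCl/AcOH in THF opens F2 at the secondary carbon in the trans-diaxial sense to the chlorohydrin (1R,2R,4S)-2-chloro-1-methyl-4-(prop-1-en-2-yl)cyclohexan-1-ol F3. Me3SiBr at −20 °C then replaces the axial tertiary hydroxyl by bromide with retention (axial attack on the cation flanked by the antiperiplanar chlorine) to give the diaxial bromochloride 5, which is warmed in MeCN with Et4NCl as in step 3, so that the fallback comes back to the route at 6.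

Step 8. The α-branched keto ester 12 is a demanding substrate, its ring CH can epimerise under the mildly basic conditions, and the facial sense rests on the choice of catalyst enantiomer. The fallback builds the tertiary carbinol without any ketone. It sets out from allylic alcohol 7, isolated after the SeO2 stage of step 4. Sharpless asymmetric epoxidation (Ti(OiPr)4, L-(+)-diethyl tartrate, t-BuOOH, 4 Å sieves, CH2Cl2, −20 °C; the tartrate enantiomer is the one that gives the 2S epoxide, and the two epoxide epimers are separable diastereomers) gives the epoxy alcohol [(2S)-2-[(1S,3S,4S)-3-bromo-4-chloro-4-methylcyclohexyl]oxiran-2-yl]methanol F4. (2-Methylprop-1-en-1-yl)magnesium bromide with catalytic CuBr·SMe2 at −30 °C opens the epoxide at its CH2 terminus to the diol (2S)-2-[(1S,3S,4S)-3-bromo-4-chloro-4-methylcyclohexyl]-5-methylhex-4-ene-1,2-diol F5. SO3·pyridine/DMSO/iPr2NEt oxidises the primary alcohol to the hydroxy aldehyde (2S)-2-[(1S,3S,4S)-3-bromo-4-chloro-4-methylcyclohexyl]-2-hydroxy-5-methylhex-4-enal F6, and NaClO2/NaH2PO4 with 2-methylbut-2-ene as scavenger gives acid 17, where the fallback comes back to the route.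

Step 13. The lactone carbonyl is flanked by a quaternary silyloxy carbon and a gem-dimethyl carbon, the aluminium in the reagent is Lewis acidic towards the tertiary chloride, and the product is acid-labile. The fallback replaces the methylidene transfer by addition and dehydration. It sets out from 19: MeLi (1.1 equiv, THF, −78 °C) adds once to the lactone to give the lactol (3S,5R)-5-bromo-3-[(1S,3S,4S)-3-bromo-4-chloro-4-methylcyclohexyl]-2,6,6-trimethyl-3-[(trimethylsilyl)oxy]oxan-2-ol F7 (both anomers). Dehydration with (CF3CO)2O/pyridine/DMAP at 0 °C can only give the exocyclic alkene, because C-3 is quaternary, and so leads to 20, where the fallback comes back to the route.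

**Further compounds**
F1 | step 3 | (1R,2R,4S)-2-bromo-1-methyl-4-(prop-1-en-2-yl)cyclohexan-1-ol | C=C(C)[C@H]1CC[C@@](C)(O)[C@H](Br)C1
F2 | step 3 | trans-(S)-limonene 1,2-oxide, (1R,2S,4S)-1,2-epoxy-p-menth-8-ene | C=C(C)[C@H]1CC[C@@]2(C)O[C@H]2C1
F3 | step 3 | (1R,2R,4S)-2-chloro-1-methyl-4-(prop-1-en-2-yl)cyclohexan-1-ol | C=C(C)[C@H]1CC[C@@](C)(O)[C@H](Cl)C1
F4 | step 8 | [(2S)-2-[(1S,3S,4S)-3-bromo-4-chloro-4-methylcyclohexyl]oxiran-2-yl]methanol | OC[C@]2(CO2)[C@H]1CC[C@](C)(Cl)[C@@H](Br)C1
F5 | step 8 | (2S)-2-[(1S,3S,4S)-3-bromo-4-chloro-4-methylcyclohexyl]-5-methylhex-4-ene-1,2-diol | OC[C@](O)(CC=C(C)C)[C@H]1CC[C@](C)(Cl)[C@@H](Br)C1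
F6 | step 8 | (2S)-2-[(1S,3S,4S)-3-bromo-4-chloro-4-methylcyclohexyl]-2-hydroxy-5-methylhex-4-enal | O=C[C@](O)(CC=C(C)C)[C@H]1CC[C@](C)(Cl)[C@@H](Br)C1
F7 | step 13 | (3S,5R)-5-bromo-3-[(1S,3S,4S)-3-bromo-4-chloro-4-methylcyclohexyl]-2,6,6-trimethyl-3-[(trimethylsilyl)oxy]oxan-2-ol | CC1(O)OC(C)(C)[C@H](Br)C[C@]1(O[Si](C)(C)C)[C@H]1CC[C@](C)(Cl)[C@@H](Br)C1
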